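**Retrosynthetic overview**
1. The target comes from a trichloro diol by carbamoylation and MOM removal. That diol comes from a C2-symmetric bis(2-bromo-4,4-dichlorobutyl) macrocycle by one radical reduction, which removes both C–Br bonds and one of four equivalent C–Cl bonds. The macrocycle comes from a C2-symmetric 7,20-diallyl[7.7]paracyclophane-1,14-diol by Kharasch addition of BrCHCl2.
2. Key disconnection: both C6–C7 bonds are cut at once, giving two copies of one monomer with a primary alkyl Bpin (C6) and a secondary benzylic carbamate (C7). In the forward sense, a 24-membered bis-boronate contracts to the 22-membered carbocycle by two 1,2-metalate shifts, and B is then exchanged for H.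
3. In the monomer, C7 comes from DMF (ortho-lithiation) and the allyl group from an asymmetric allylboration. The Ar–C1 bond comes from a 1,2-aryl shift from an aryl Bpin onto a sparteine-lithiated carbamate, which sets C1. C2 comes from (R)-3-bromo-2-methylpropan-1-ol.
4. Ring order: both benzene rings are bought as resorcinol. The only ring made is the macrocycle, first as the boron-containing 24-ring and then as the 22-ring.

Assumption: cyclophane numbering is used (C1/C14 carry the carbamates, C2/C15 the methyl groups, C7/C20 the side chains), so the SMILES reads 1R,2S,7S,14R,15S,20S.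

**Step 1**
Reactants: 1 resorcinol
Product: 2 1,3-bis(methoxymethoxy)benzene
Conditions: NaH (2.4 equiv), MOMCl (2.4 equiv), DMF, 0 °C to rt
Reagents that add atoms: chloromethyl methyl ether (MOMCl), COCCl
Why: Williamson-type O-alkylation of both phenoxides installs MOM groups that later direct lithiation between them and come off under mild acid.

**Step 2**
Reactants: 2 1,3-bis(methoxymethoxy)benzene
Product: 3 2-[3,5-bis(methoxymethoxy)phenyl]-4,4,5,5-tetramethyl-1,3,2-dioxaborolane
Conditions: [Ir(OMe)(cod)]2 (1 mol%), dtbpy (2 mol%), B2pin2 (1.0 equiv), THF, 80 °C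
Reagents that add atoms: bis(pinacolato)diboron, CC1(C)OB(OC1(C)C)B1OC(C)(C)C(C)(C)O1
Why: Sterically controlled iridium-catalysed aromatic C–H borylation takes the only C–H that has no ortho substituent, as it does for other 1,3-disubstituted arenes.

**Step 3**
Reactants: 4 (R)-3-bromo-2-methylpropan-1-ol
Product: 5 (R)-3-bromo-2-methylpropyl N,N-diisopropylcarbamate
Conditions: i-Pr2NC(O)Cl, Et3N, DMAP (cat.), CH2Cl2, reflux
Reagents that add atoms: N,N-diisopropylcarbamoyl chloride, CC(C)N(C(C)C)C(Cl)=O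
Why: O-carbamoylation gives the Hoppe carbamate without touching the bought stereocenter, which becomes C2.

**Step 4**
Reactants: 5 (R)-3-bromo-2-methylpropyl N,N-diisopropylcarbamate; 6 1-bromo-3-chloropropane
Product: 8 (S)-6-chloro-2-methylhexyl N,N-diisopropylcarbamate, via Grignard reagent 7 (not isolated)
Conditions: Mg, THF, 40 °C; then 6 (1.5 equiv), Li2CuCl4 (3 mol%), THF, −10 °C to rt
Reagents that add atoms: none
Why: Kochi-type copper-catalysed sp3–sp3 Grignard coupling reacts at C–Br much faster than at C–Cl, the hindered carbamate resists the Grignard carbon, and C2 is not involved (the descriptor changes only because the priorities change).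

**Step 5**
Reactants: 8 (S)-6-chloro-2-methylhexyl N,N-diisopropylcarbamate; 3 2-[3,5-bis(methoxymethoxy)phenyl]-4,4,5,5-tetramethyl-1,3,2-dioxaborolane
Product: 12 (1R,2S)-1-[3,5-bis(methoxymethoxy)phenyl]-6-chloro-2-methylhexan-1-ol, via lithiated carbamate 9 (not isolated), via boronate complex 10 (not isolated), via benzylic boronic ester 11 (not isolated)
Conditions: s-BuLi, (−)-sparteine, Et2O, −78 °C, 5 h; 3, −78 °C; MgBr2·OEt2, reflux; then NaOH, H2O2, THF, 0 °C
Reagents that add atoms: hydrogen peroxide, OO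
Why: In this Hoppe–Aggarwal lithiation–borylation, (−)-sparteine directs removal of the pro-S hydrogen, boron enters with retention, the electron-rich aryl group makes a 1,2-shift from B to C1 with inversion as the carbamate leaves, and oxidation with retention gives 1R under reagent control, syn to the C2 methyl group.

**Step 6**
Reactants: 12 (1R,2S)-1-[3,5-bis(methoxymethoxy)phenyl]-6-chloro-2-methylhexan-1-ol
Product: 13 tert-butyl{(1R,2S)-1-[3,5-bis(methoxymethoxy)phenyl]-6-chloro-2-methylhexyloxy}dimethylsilane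
Conditions: TBSCl, imidazole, DMF, 40 °C
Reagents that add atoms: tert-butyldimethylsilyl chloride, CC(C)(C)[Si](C)(C)Cl
Why: Silylation masks the only acidic hydrogen before the organolithium steps, and the fluoride used in step 11 removes the group at no extra cost.

**Step 7**
Reactants: 13 tert-butyl{(1R,2S)-1-[3,5-bis(methoxymethoxy)phenyl]-6-chloro-2-methylhexyloxy}dimethylsilane; 14 N,N-dimethylformamide
Product: 16 4-[(1R,2S)-1-(tert-butyldimethylsilyloxy)-6-chloro-2-methylhexyl]-2,6-bis(methoxymethoxy)benzaldehyde, via aryllithium 15 (not isolated)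
Conditions: s-BuLi, TMEDA, THF, −78 °C, 1 h; 14, −78 to 0 °C; aq. work-up
Reagents that add atoms: none
Why: Directed ortho-metalation occurs at the position flanked by both MOM ethers (cooperative direction), −78 °C spares the primary chloride, and formylation brings in C7.

**Step 8**
Reactants: 16 4-[(1R,2S)-1-(tert-butyldimethylsilyloxy)-6-chloro-2-methylhexyl]-2,6-bis(methoxymethoxy)benzaldehyde; 17 allylmagnesium bromide
Product: 19 (1R)-1-{4-[(1R,2S)-1-(tert-butyldimethylsilyloxy)-6-chloro-2-methylhexyl]-2,6-bis(methoxymethoxy)phenyl}but-3-en-1-ol, via B-allyldiisopinocampheylborane 18 (not isolated)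
Conditions: 17, (+)-Ipc2BOMe, Et2O, 0 °C to rt; 16, −78 °C; then NaOH, H2O2
Reagents that add atoms: none
Why: Brown asymmetric allylboration through a closed chair transition state gives the R carbinol from aryl aldehydes with the reagent of the (−)-α-pinene series, and the remote C1/C2 centres do not interfere.

**Step 9**
Reactants: 19 (1R)-1-{4-[(1R,2S)-1-(tert-butyldimethylsilyloxy)-6-chloro-2-methylhexyl]-2,6-bis(methoxymethoxy)phenyl}but-3-en-1-ol
Product: 20 (1R)-1-{4-[(1R,2S)-1-(tert-butyldimethylsilyloxy)-6-chloro-2-methylhexyl]-2,6-bis(methoxymethoxy)phenyl}but-3-en-1-yl N,N-diisopropylcarbamate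
Conditions: NaH, i-Pr2NC(O)Cl, THF, 0 to 60 °C
Reagents that add atoms: N,N-diisopropylcarbamoyl chloride, CC(C)N(C(C)C)C(Cl)=O
Why: O-carbamoylation of the sodium alkoxide overcomes the hindrance of the two ortho MOM ethers and leaves the C–O bond, and so the configuration, untouched.

**Step 10**
Reactants: 20 (1R)-1-{4-[(1R,2S)-1-(tert-butyldimethylsilyloxy)-6-chloro-2-methylhexyl]-2,6-bis(methoxymethoxy)phenyl}but-3-en-1-yl N,N-diisopropylcarbamate
Product: 21 (1R)-1-{4-[(1R,2S)-1-(tert-butyldimethylsilyloxy)-2-methyl-6-(pinacolatoboryl)hexyl]-2,6-bis(methoxymethoxy)phenyl}but-3-en-1-yl N,N-diisopropylcarbamate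
Conditions: CuI (10 mol%), PPh3 (13 mol%), LiOMe, n-Bu4NI, B2pin2, DMF, 40 °C
Reagents that add atoms: bis(pinacolato)diboron, CC1(C)OB(OC1(C)C)B1OC(C)(C)C(C)(C)O1
Why: Copper-catalysed boryl substitution of a primary alkyl halide, with iodide as shuttle for the chloride, places boron on C6, and the PPh3-ligated boryl copper species adds only sluggishly to an unactivated terminal alkene.

**Step 11**
Reactants: 21 (1R)-1-{4-[(1R,2S)-1-(tert-butyldimethylsilyloxy)-2-methyl-6-(pinacolatoboryl)hexyl]-2,6-bis(methoxymethoxy)phenyl}but-3-en-1-yl N,N-diisopropylcarbamate (two molecules)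
Product: 25 (1R,2S,7S,14R,15S,20S)-7,20-diallyl-2,15-dimethyl-tetra-O-MOM-[7.7]paracyclophane-1,14-diol, via lithiated monomer 22 (not isolated), via macrocyclic bis-boronate 23 (not isolated), via macrocyclic bis-boronic ester 24 (not isolated)
Conditions: LiN(i-Pr)2 (1.4 equiv per carbamate, syringe pump, 8 h), Et2O, 3 mM, −20 °C; MgBr2·OEt2, MeOH, −20 to 35 °C; solvent swap, TBAF·3H2O, PhMe, 50 °C
Reagents that add atoms: none
Why: Proposed new method: LiN(i-Pr)2 does not bind an alkyl Bpin irreversibly but can remove the carbamate-activated benzylic C7–H (helped by the two flanking MOM oxygens), so each carbanion is borylated with retention as soon as it forms; carbanion-to-boron pairing allows only head-to-tail union, and the monomeric closure would be a strained [8]paracyclophane-type ring, so two units close to the 24-membered bis-boronate 23; on warming with MgBr2/MeOH each C6 migrates from boron to C7 antiperiplanar to the departing carbamate (inversion at C7), which pushes both boron atoms out of the ring (24 to 22 atoms) and forms both C6–C7 bonds with the configuration set by 21; fluoride and water then replace B by H with retention (7S,20S) and remove both silyl groups; the closest known reaction type is the in situ lithiation–borylation of secondary benzylic carbamates followed by protodeboronation of tertiary benzylic boronic esters, known only intermolecularly and never as a ring-forming, ring-contracting cyclodimerisation.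

**Step 12**
Reactants: 25 (1R,2S,7S,14R,15S,20S)-7,20-diallyl-2,15-dimethyl-tetra-O-MOM-[7.7]paracyclophane-1,14-diol; 26 bromodichloromethane
Product: 27 (1R,2S,7S,14R,15S,20S)-7,20-bis(2-bromo-4,4-dichlorobutyl)-2,15-dimethyl-tetra-O-MOM-[7.7]paracyclophane-1,14-diol (CHBr centres as mixtures)
Conditions: 26 (8 equiv), fac-Ir(ppy)3 (1 mol%), MeCN, blue LED, rt
Reagents that add atoms: none
Why: In this Kharasch atom-transfer radical addition the electrophilic dichloromethyl radical adds to the terminal CH2 of each allyl group and the secondary radical takes Br (the weakest bond) from 26, which completes the four-carbon side chains with a CHCl2 terminus; the new CHBr centres are erased in step 13.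

**Step 13**
Reactants: 27 (1R,2S,7S,14R,15S,20S)-7,20-bis(2-bromo-4,4-dichlorobutyl)-2,15-dimethyl-tetra-O-MOM-[7.7]paracyclophane-1,14-diol
Product: 28 (1R,2S,7S,14R,15S,20S)-7-(4-chlorobutyl)-20-(4,4-dichlorobutyl)-2,15-dimethyl-tetra-O-MOM-[7.7]paracyclophane-1,14-diol
Conditions: Bu3SnH (2.9 equiv), (PhSe)2 (10 mol%), AIBN, PhMe, 80 °C; KF work-up; preparative HPLC
Reagents that add atoms: none
Why: In this radical-chain hydrodehalogenation the stannyl radical takes secondary Br much faster than Cl of CHCl2, and that much faster than Cl of CH2Cl, so once both bromides are gone the third equivalent removes one of four symmetry-equivalent chlorines, any of which gives 28 (statistical ceiling 50%, expected about 40%, with under-reduced material recycled); PhSeH formed in the flask traps the α-chloro radical before a 1,5-hydrogen shift from C7 could scramble that centre.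

**Step 14**
Reactants: 28 (1R,2S,7S,14R,15S,20S)-7-(4-chlorobutyl)-20-(4,4-dichlorobutyl)-2,15-dimethyl-tetra-O-MOM-[7.7]paracyclophane-1,14-diol
Product: 30 target CNP0310589.1, via bis(N-trichloroacetylcarbamate) 29 (not isolated)
Conditions: Cl3CC(O)NCO (2.5 equiv), CH2Cl2, 0 °C; evaporate; HCl (1.25 M in MeOH), 35 °C
Reagents that add atoms: trichloroacetyl isocyanate, O=C=NC(=O)C(Cl)(Cl)Cl
Why: Isocyanate addition (Kocovsky carbamate synthesis) followed by acid methanolysis removes the very electrophilic trichloroacetyl groups and all four MOM acetals in one operation; the benzylic carbamates survive because the ring oxygens are meta to C1/C14 and cannot stabilise a benzylic cation, and no stereocenter is touched.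

**Compound list**
1 | resorcinol | Oc1cccc(O)c1 | starting material
2 | 1,3-bis(methoxymethoxy)benzene | COCOc1cccc(OCOC)c1 | intermediate
3 | 2-[3,5-bis(methoxymethoxy)phenyl]-4,4,5,5-tetramethyl-1,3,2-dioxaborolane | COCOc1cc(OCOC)cc(c1)B1OC(C)(C)C(C)(C)O1 | intermediate
4 | (R)-3-bromo-2-methylpropan-1-ol | OC[C@@H](C)CBr | starting material
5 | (R)-3-bromo-2-methylpropyl N,N-diisopropylcarbamate | CC(C)N(C(C)C)C(=O)OC[C@@H](C)CBr | intermediate
6 | 1-bromo-3-chloropropane | ClCCCBr | starting material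
7 | [(R)-3-(diisopropylcarbamoyloxy)-2-methylpropyl]magnesium bromide | CC(C)N(C(C)C)C(=O)OC[C@@H](C)C[Mg]Br | intermediate
8 | (S)-6-chloro-2-methylhexyl N,N-diisopropylcarbamate | CC(C)N(C(C)C)C(=O)OC[C@@H](C)CCCCCl | intermediate
9 | (1S,2S)-6-chloro-1-lithio-2-methylhexyl N,N-diisopropylcarbamate (sparteine complex, ligand not drawn) | CC(C)N(C(C)C)C(=O)O[C@@H]([Li])[C@@H](C)CCCCCl | intermediate
10 | lithium [3,5-bis(methoxymethoxy)phenyl][(1S,2S)-6-chloro-1-(diisopropylcarbamoyloxy)-2-methylhexyl](pinacolato)borate | CC(C)N(C(C)C)C(=O)O[C@@H]([B-]1(OC(C)(C)C(C)(C)O1)c1cc(OCOC)cc(OCOC)c1)[C@@H](C)CCCCCl.[Li+] | intermediate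
11 | 2-{(1R,2S)-1-[3,5-bis(methoxymethoxy)phenyl]-6-chloro-2-methylhexyl}-4,4,5,5-tetramethyl-1,3,2-dioxaborolane | COCOc1cc(cc(OCOC)c1)[C@H](B1OC(C)(C)C(C)(C)O1)[C@@H](C)CCCCCl | intermediate
12 | (1R,2S)-1-[3,5-bis(methoxymethoxy)phenyl]-6-chloro-2-methylhexan-1-ol | COCOc1cc(cc(OCOC)c1)[C@H](O)[C@@H](C)CCCCCl | intermediate
13 | tert-butyl{(1R,2S)-1-[3,5-bis(methoxymethoxy)phenyl]-6-chloro-2-methylhexyloxy}dimethylsilane | COCOc1cc(cc(OCOC)c1)[C@H](O[Si](C)(C)C(C)(C)C)[C@@H](C)CCCCCl | intermediate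
14 | N,N-dimethylformamide | CN(C)C=O | starting material
15 | aryllithium from 13, lithium between the two MOM ethers | COCOc1cc(cc(OCOC)c1[Li])[C@H](O[Si](C)(C)C(C)(C)C)[C@@H](C)CCCCCl | intermediate
16 | 4-[(1R,2S)-1-(tert-butyldimethylsilyloxy)-6-chloro-2-methylhexyl]-2,6-bis(methoxymethoxy)benzaldehyde | COCOc1cc(cc(OCOC)c1C=O)[C@H](O[Si](C)(C)C(C)(C)C)[C@@H](C)CCCCCl | intermediate
17 | allylmagnesium bromide | C=CC[Mg]Br | starting material
18 | (+)-B-allyldiisopinocampheylborane ((−)-α-pinene series) | C=CCB([C@H]1C[C@H]2C[C@@H]([C@@H]1C)C2(C)C)[C@H]1C[C@H]2C[C@@H]([C@@H]1C)C2(C)C | intermediate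
19 | (1R)-1-{4-[(1R,2S)-1-(tert-butyldimethylsilyloxy)-6-chloro-2-methylhexyl]-2,6-bis(methoxymethoxy)phenyl}but-3-en-1-ol | C=CC[C@@H](O)c1c(OCOC)cc(cc1OCOC)[C@H](O[Si](C)(C)C(C)(C)C)[C@@H](C)CCCCCl | intermediate
20 | N,N-diisopropylcarbamate of 19 (carbinol carbon R) | C=CC[C@@H](OC(=O)N(C(C)C)C(C)C)c1c(OCOC)cc(cc1OCOC)[C@H](O[Si](C)(C)C(C)(C)C)[C@@H](C)CCCCCl | intermediate
21 | monomer: 20 with Cl replaced by Bpin | C=CC[C@@H](OC(=O)N(C(C)C)C(C)C)c1c(OCOC)cc(cc1OCOC)[C@H](O[Si](C)(C)C(C)(C)C)[C@@H](C)CCCCB1OC(C)(C)C(C)(C)O1 | intermediate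
22 | 21 lithiated at the benzylic carbamate carbon (R, retention) | C=CC[C@@]([Li])(OC(=O)N(C(C)C)C(C)C)c1c(OCOC)cc(cc1OCOC)[C@H](O[Si](C)(C)C(C)(C)C)[C@@H](C)CCCCB1OC(C)(C)C(C)(C)O1 | intermediate
23 | 24-membered dilithium bis-boronate, head-to-tail cyclic dimer with both C6–B–C7 units in the ring (carbamate carbons R) | C[C@H]1CCCC[B-]3(OC(C)(C)C(C)(C)O3)[C@@](OC(=O)N(C(C)C)C(C)C)(CC=C)c2c(OCOC)cc(cc2OCOC)[C@H](O[Si](C)(C)C(C)(C)C)[C@@H](C)CCCC[B-]3(OC(C)(C)C(C)(C)O3)[C@@](OC(=O)N(C(C)C)C(C)C)(CC=C)c2c(OCOC)cc(cc2OCOC)[C@@H]1O[Si](C)(C)C(C)(C)C.[Li+].[Li+] | intermediate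
24 | (1R,2S,7S,14R,15S,20S)-7,20-diallyl-7,20-bis(pinacolatoboryl)-1,14-bis(tert-butyldimethylsilyloxy)-2,15-dimethyl-tetra-O-MOM-[7.7]paracyclophane | C[C@H]1CCCC[C@@](B3OC(C)(C)C(C)(C)O3)(CC=C)c2c(OCOC)cc(cc2OCOC)[C@H](O[Si](C)(C)C(C)(C)C)[C@@H](C)CCCC[C@@](B3OC(C)(C)C(C)(C)O3)(CC=C)c2c(OCOC)cc(cc2OCOC)[C@@H]1O[Si](C)(C)C(C)(C)C | intermediate
25 | (1R,2S,7S,14R,15S,20S)-7,20-diallyl-2,15-dimethyl-tetra-O-MOM-[7.7]paracyclophane-1,14-diol | C[C@H]1CCCC[C@@H](CC=C)c2c(OCOC)cc(cc2OCOC)[C@H](O)[C@@H](C)CCCC[C@@H](CC=C)c2c(OCOC)cc(cc2OCOC)[C@@H]1O | intermediate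
26 | bromodichloromethane | ClC(Cl)Br | starting material
27 | (1R,2S,7S,14R,15S,20S)-7,20-bis(2-bromo-4,4-dichlorobutyl)-2,15-dimethyl-tetra-O-MOM-[7.7]paracyclophane-1,14-diol (CHBr epimers) | C[C@H]1CCCC[C@@H](CC(Br)CC(Cl)Cl)c2c(OCOC)cc(cc2OCOC)[C@H](O)[C@@H](C)CCCC[C@@H](CC(Br)CC(Cl)Cl)c2c(OCOC)cc(cc2OCOC)[C@@H]1O | intermediate
28 | (1R,2S,7S,14R,15S,20S)-7-(4-chlorobutyl)-20-(4,4-dichlorobutyl)-2,15-dimethyl-tetra-O-MOM-[7.7]paracyclophane-1,14-diol | C[C@H]1CCCC[C@@H](CCCCCl)c2c(OCOC)cc(cc2OCOC)[C@H](O)[C@@H](C)CCCC[C@@H](CCCC(Cl)Cl)c2c(OCOC)cc(cc2OCOC)[C@@H]1O | intermediate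
29 | 1,14-bis(N-trichloroacetylcarbamate) of 28 | C[C@H]1CCCC[C@@H](CCCCCl)c2c(OCOC)cc(cc2OCOC)[C@H](OC(=O)NC(=O)C(Cl)(Cl)Cl)[C@@H](C)CCCC[C@@H](CCCC(Cl)Cl)c2c(OCOC)cc(cc2OCOC)[C@@H]1OC(=O)NC(=O)C(Cl)(Cl)Cl | intermediate
30 | CNP0310589.1, (1R,2S,7S,14R,15S,20S)-7-(4-chlorobutyl)-20-(4,4-dichlorobutyl)-2,15-dimethyl[7.7]paracyclophane-tetraol 1,14-dicarbamate | C[C@H]1CCCC[C@@H](CCCCCl)c2c(O)cc(cc2O)[C@H](OC(N)=O)[C@@H](C)CCCC[C@@H](CCCC(Cl)Cl)c2c(O)cc(cc2O)[C@@H]1OC(N)=O | target

**Step count.** Total: 14 steps. Longest linear sequence: 12 steps (steps 1, 2 and 5–14; the branch through steps 3 and 4 is equally long).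

**The three steps most likely to fail**

Step 11 (the new cyclodimerisation, with the B-to-H exchange that follows it). The amide base may be too weak for the twisted, electron-rich benzylic position. Oligomers may also compete with the cyclic dimer. The fallback sets out from 16 and comes back at 25, and it uses only known reaction types.
- NaI and PPh3 in refluxing MeCN convert the chloride of 16 into the ω-formyl phosphonium iodide F1.
- Slow addition of KN(SiMe3)2 at 3 mM in THF starts a head-to-tail double Wittig cyclodimerisation, which gives the (6Z,19Z)-diene macrocycle F2.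
- Copper hydride catalysed enantioselective hydroallylation of the two vinylarene units follows (Cu(OAc)2, DTBM-SEGPHOS, (MeO)2MeSiH, allyl diphenyl phosphate, LiOt-Bu, THF). The ligand enantiomer is chosen on a model styrene. This puts H on C6/C19 and allyl on C7/C20 and gives the bis-silyl ether F3.
- TBAF in THF then gives 25.

Step 13 (statistical removal of one chlorine). Separating the tri-, tetra- and dichloro macrocycles may be impractical. The fallback sets out from 25 and comes back at 28. It moves the desymmetrisation to the C–C bond-forming stage, so that no C–Cl bond has to be reduced.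
- Atom-transfer addition with a deficit of 26 (0.6 equiv) gives the mono-adduct F4. It differs strongly in mass and polarity from 25 and 27, so it is easily separated, and 25 is recycled.
- Iodine-atom-transfer addition of ICH2Cl (Et3B, air) to the remaining allyl group gives the mixed bromo-iodo adduct F5.
- Bu3SnH (2.2 equiv) then removes only the secondary Br and I and gives 28.

Step 14 (acid in the presence of the benzylic carbamates). Solvolysis at C1/C14 or incomplete trichloroacetyl cleavage may occur. The fallback sets out from 28 and comes back at 30, with the order of events reversed.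
- HCl in MeOH first removes the four MOM groups, giving the hexaol F6.
- An excess of Cl3CC(O)NCO acylates all six hydroxy groups, giving the hexakis(N-trichloroacetylcarbamate) F7.
- K2CO3 in aqueous MeOH cleaves the trichloroacetyl groups. It also cleaves the four aryl carbamates by E1cB loss of isocyanic acid.
- The two alkyl carbamates are inert to this, and 30 results.

**Further compounds**
F1 | step 11 | {(5S,6R)-6-(tert-butyldimethylsilyloxy)-6-[4-formyl-3,5-bis(methoxymethoxy)phenyl]-5-methylhexyl}triphenylphosphonium iodide | COCOc1cc(cc(OCOC)c1C=O)[C@H](O[Si](C)(C)C(C)(C)C)[C@@H](C)CCCC[P+](c1ccccc1)(c1ccccc1)c1ccccc1.[I-]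
F2 | step 11 | (1R,2S,6Z,14R,15S,19Z)-1,14-bis(tert-butyldimethylsilyloxy)-2,15-dimethyl-tetra-O-MOM-[7.7]paracyclophane-6,19-diene | C[C@H]1CCC/C=C\c2c(OCOC)cc(cc2OCOC)[C@H](O[Si](C)(C)C(C)(C)C)[C@@H](C)CCC/C=C\c2c(OCOC)cc(cc2OCOC)[C@@H]1O[Si](C)(C)C(C)(C)C
F3 | step 11 | bis(tert-butyldimethylsilyl) ether of 25 | C[C@H]1CCCC[C@@H](CC=C)c2c(OCOC)cc(cc2OCOC)[C@H](O[Si](C)(C)C(C)(C)C)[C@@H](C)CCCC[C@@H](CC=C)c2c(OCOC)cc(cc2OCOC)[C@@H]1O[Si](C)(C)C(C)(C)C
F4 | step 13 | 7-allyl-20-(2-bromo-4,4-dichlorobutyl) mono-adduct of 25 | C[C@H]1CCCC[C@@H](CC=C)c2c(OCOC)cc(cc2OCOC)[C@H](O)[C@@H](C)CCCC[C@@H](CC(Br)CC(Cl)Cl)c2c(OCOC)cc(cc2OCOC)[C@@H]1O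
F5 | step 13 | 7-(4-chloro-2-iodobutyl)-20-(2-bromo-4,4-dichlorobutyl) mixed adduct | C[C@H]1CCCC[C@@H](CC(I)CCCl)c2c(OCOC)cc(cc2OCOC)[C@H](O)[C@@H](C)CCCC[C@@H](CC(Br)CC(Cl)Cl)c2c(OCOC)cc(cc2OCOC)[C@@H]1O
F6 | step 14 | hexaol: 28 without the four MOM groups | C[C@H]1CCCC[C@@H](CCCCCl)c2c(O)cc(cc2O)[C@H](O)[C@@H](C)CCCC[C@@H](CCCC(Cl)Cl)c2c(O)cc(cc2O)[C@@H]1O
F7 | step 14 | hexakis(N-trichloroacetylcarbamate) of F6 | C[C@H]1CCCC[C@@H](CCCCCl)c2c(OC(=O)NC(=O)C(Cl)(Cl)Cl)cc(cc2OC(=O)NC(=O)C(Cl)(Cl)Cl)[C@H](OC(=O)NC(=O)C(Cl)(Cl)Cl)[C@@H](C)CCCC[C@@H](CCCC(Cl)Cl)c2c(OC(=O)NC(=O)C(Cl)(Cl)Cl)cc(cc2OC(=O)NC(=O)C(Cl)(Cl)Cl)[C@@H]1OC(=O)NC(=O)C(Cl)(Cl)Cl
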